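Ring A, the cyclohexa-2,5-dienone, is not bought as an arene but closed last, between its carbonyl carbon C1 and the adjacent CH (C2). All six ring carbons come from methyl sorbate, whose C4 is joined to the diaryl ketone carbon C7. The precursor is thus an open-chain (2E)-4-(diarylhydroxymethyl)hexa-2,5-dienoic acid. Activation and loss of the doubly allylic C4–H give a dienylketene. Its 6π electrocyclisation forms C1–C2, and enolisation plus loss of the C7 hydroxyl as water unveil the quinone methide in the same flask. The step exploits the para relation between C1=O and the exocyclic C4=C7 bond: ring A is the dehydrated keto form of a 4-substituted phenol.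

Key step: step 11

Assumption: the target is taken as the open quinone methide drawn. It has no stereocentre, ring A and the 4-hydroxyphenyl ring on C7 exchange roles by proton transfer, and addition of the 2'-phenol to C7 is treated as a reversible side equilibrium.

Abbreviations used in names:
- MOM = methoxymethyl.
- Ar = 4-(methoxymethoxy)phenyl.
- BA = 2',4'-bis(methoxymethoxy)-4-[(methoxymethoxy)methyl]-3-{[4-(methoxymethoxy)phenyl]ethynyl}biphenyl-2-yl.
- Ring A carbons are C1 (C=O) to C6, and the methide carbon is C7.

Step 1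
Reactants: 1 (2-bromo-4-chlorophenyl)methanol
Product: 2 2-bromo-4-chloro-1-[(methoxymethoxy)methyl]benzene
Conditions: MOMCl, iPr2NEt, CH2Cl2, 0 °C to rt
Reagents that add atoms: chloromethyl methyl ether, COCCl
Why: O-alkylation of the primary alcohol with the reactive α-chloro ether should give an acetal that tolerates LDA, organometallic reagents and palladium catalysis.

Step 2
Reactants: 2 2-bromo-4-chloro-1-[(methoxymethoxy)methyl]benzene; 3 4-(methoxymethoxy)benzaldehyde
Product: 5 {2-bromo-6-chloro-3-[(methoxymethoxy)methyl]phenyl}[4-(methoxymethoxy)phenyl]methanol (racemic), via aryllithium 4 (not isolated)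
Conditions: LDA, THF, −78 °C; then 3, −78 °C; aq. NH4Cl
Reagents that add atoms: none
Why: Directed ortho-metalation removes the most acidic C–H, the one flanked by bromine and chlorine, to give a 2,6-dihaloaryllithium that is stable at −78 °C, and its 1,2-addition to the aldehyde sets the C7–aryl bond (the racemic carbinol centre is removed in step 3).

Step 3
Reactants: 5 {2-bromo-6-chloro-3-[(methoxymethoxy)methyl]phenyl}[4-(methoxymethoxy)phenyl]methanol
Product: 6 {2-bromo-6-chloro-3-[(methoxymethoxy)methyl]phenyl}[4-(methoxymethoxy)phenyl]methanone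
Conditions: Dess–Martin periodinane, CH2Cl2, rt
Reagents that add atoms: none
Why: Dess–Martin oxidation of a secondary diaryl carbinol is fast under near-neutral conditions that leave MOM ethers and aryl halides untouched.

Step 4
Reactants: 3 4-(methoxymethoxy)benzaldehyde
Product: 7 1-ethynyl-4-(methoxymethoxy)benzene
Conditions: dimethyl (1-diazo-2-oxopropyl)phosphonate, K2CO3, MeOH, rt
Reagents that add atoms: dimethyl (1-diazo-2-oxopropyl)phosphonate, COP(=O)(OC)C(=[N+]=[N-])C(C)=O
Why: The Ohira–Bestmann variant of the Seyferth–Gilbert homologation converts an aryl aldehyde into the terminal alkyne under mild carbonate conditions.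

Step 5
Reactants: 6 {2-bromo-6-chloro-3-[(methoxymethoxy)methyl]phenyl}[4-(methoxymethoxy)phenyl]methanone; 7 1-ethynyl-4-(methoxymethoxy)benzene
Product: 8 {6-chloro-3-[(methoxymethoxy)methyl]-2-{[4-(methoxymethoxy)phenyl]ethynyl}phenyl}[4-(methoxymethoxy)phenyl]methanone
Conditions: PdCl2(PPh3)2, CuI, Et3N, DMF, 70 °C
Reagents that add atoms: none
Why: In this Sonogashira coupling, zerovalent palladium bearing triphenylphosphine should insert into the C–Br bond, activated by the ortho aroyl group, much faster than into the C–Cl bond.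

Step 6
Reactants: 9 4-bromobenzene-1,3-diol (4-bromoresorcinol)
Product: 10 1-bromo-2,4-bis(methoxymethoxy)benzene
Conditions: MOMCl, iPr2NEt, CH2Cl2, 0 °C to rt
Reagents that add atoms: chloromethyl methyl ether, COCCl
Why: Double O-alkylation protects both phenols, and the ortho MOM group later stabilises the aryllithium where a silyl ether would migrate to carbon.

Step 7
Reactants: 10 1-bromo-2,4-bis(methoxymethoxy)benzene; 8 {6-chloro-3-[(methoxymethoxy)methyl]-2-{[4-(methoxymethoxy)phenyl]ethynyl}phenyl}[4-(methoxymethoxy)phenyl]methanone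
Product: 13 (BA)(Ar)methanone, via aryllithium 11 (not isolated), via arylzinc chloride 12 (not isolated)
Conditions: 10, n-BuLi, THF, −78 °C; ZnCl2, to rt; then 8, Pd2(dba)3, SPhos, THF, 65 °C
Reagents that add atoms: none
Why: In this Negishi coupling, bromine–lithium exchange and transmetalation give an arylzinc reagent that ignores the ketone, and the bulky biarylphosphine allows oxidative addition into the hindered aryl chloride and formation of the di-ortho-substituted biaryl bond.

Step 8
Reactants: 14 methyl (2E,4E)-hexa-2,4-dienoate (methyl sorbate)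
Product: 15 methyl (2E,4E)-6-bromohexa-2,4-dienoate
Conditions: NBS, AIBN (cat.), PhCl, 90 °C
Reagents that add atoms: N-bromosuccinimide, O=C1CCC(=O)N1Br
Why: In this Wohl–Ziegler bromination, hydrogen abstraction from the terminal methyl group gives an ester-stabilised pentadienyl radical that is brominated at its terminus, so the conjugated E,E-dienoate is kept.

Step 9
Reactants: 13 (BA)(Ar)methanone; 15 methyl (2E,4E)-6-bromohexa-2,4-dienoate
Product: 17 methyl (2E)-4-[(Ar)(BA)(hydroxy)methyl]hexa-2,5-dienoate (mixture of diastereomers), via pentadienylindium dibromide 16 (not isolated)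
Conditions: In powder, DMF–THF, rt to 45 °C; aq. NH4Cl
Reagents that add atoms: none
Why: In this Barbier-type indium-mediated γ-pentadienylation (vinylogous Reformatsky reaction), the reagent carries the metal on sorbate C6 and should attack the ketone through a six-membered transition state at C4, which keeps the enoate conjugated and frees the terminal vinyl group, while the two new stereocentres (C4, C7) arise unselectively and are erased in step 11.

Step 10
Reactants: 17 methyl (2E)-4-[(Ar)(BA)(hydroxy)methyl]hexa-2,5-dienoate
Product: 18 (2E)-4-[(Ar)(BA)(hydroxy)methyl]hexa-2,5-dienoic acid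
Conditions: Me3SnOH, ClCH2CH2Cl, 70 °C; cold dilute aq. HCl wash
Reagents that add atoms: trimethyltin hydroxide, C[Sn](C)(C)O
Why: Trimethyltin hydroxide cleaves unhindered methyl esters under essentially neutral conditions, which should avoid the C7 alkoxide that would trigger retro-addition or attack on the neighbouring alkyne.

Step 11
Reactants: 18 (2E)-4-[(Ar)(BA)(hydroxy)methyl]hexa-2,5-dienoic acid
Product: 22 penta-O-MOM selaginellin F (4-[(Ar)(BA)methylidene]cyclohexa-2,5-dien-1-one), via dienylketene 19 (not isolated), via cyclohexa-2,4-dienone 20 (not isolated), via hydroxyphenyl carbinol 21 (not isolated)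
Conditions: 2-chloro-1-methylpyridinium iodide, Et3N, ClCH2CH2Cl, slow addition of 18 (final 0.005 M), rt to 60 °C; then PPTS, rt
Reagents that add atoms: none
Why: The acyloxypyridinium salt of 18 should lose the doubly allylic C4–H to Et3N (1,4-elimination, the vinylketene synthesis from α,β-unsaturated acyl derivatives) to give dienylketene 19, whose thermal disrotatory 6π electrocyclisation joins the ketene carbon C1 to the vinyl terminus C2. This is the ring-closing event of the cyclobutenone-based and dienoic-acid-based phenol annulations, so one six-membered carbocycle is closed in a pericyclic mode that leaves no alternative ring size. Dienone 20 enolises to phenol 21, and the benzylic C7–OH, stabilised by three donor aryl groups, then leaves as water under PPTS (fuchsone formation), which moves the unsaturation into the exocyclic C4=C7 bond. No stereocentre is created and the two of 18 (C4, C7) are erased, so the diastereomer mixture converges on one product. The selectivity needed is the geometry of the new C4=C5 bond (vinyl cis to the ketene arm): the very large C7 substituent should take the position cis to H5, and only that isomer can cyclise. The E enoic acid cannot lactonise with C7–OH, and high dilution with slow addition should keep ketene dimerisation and acylation of 21 behind the intramolecular closure.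

Step 12
Reactants: 22 penta-O-MOM selaginellin F
Product: 23 selaginellin F
Conditions: 3 M aq. HCl, THF–iPrOH, 40 °C; then aq. NaHCO3
Reagents that add atoms: none
Why: Acid-catalysed acetal hydrolysis removes the four aryl and the one benzylic MOM group, while the quinone methide is only reversibly protonated to its triarylcarbenium ion and should be regenerated on neutralisation.

Compound list
1 | (2-bromo-4-chlorophenyl)methanol | OCc1ccc(Cl)cc1Br | starting material
2 | 2-bromo-4-chloro-1-[(methoxymethoxy)methyl]benzene | COCOCc1ccc(Cl)cc1Br | intermediate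
3 | 4-(methoxymethoxy)benzaldehyde | COCOc1ccc(C=O)cc1 | starting material
4 | {2-bromo-6-chloro-3-[(methoxymethoxy)methyl]phenyl}lithium | COCOCc1ccc(Cl)c([Li])c1Br | intermediate
5 | {2-bromo-6-chloro-3-[(methoxymethoxy)methyl]phenyl}[4-(methoxymethoxy)phenyl]methanol (racemic) | COCOCc1ccc(Cl)c(C(O)c2ccc(OCOC)cc2)c1Br | intermediate
6 | {2-bromo-6-chloro-3-[(methoxymethoxy)methyl]phenyl}[4-(methoxymethoxy)phenyl]methanone | COCOCc1ccc(Cl)c(C(=O)c2ccc(OCOC)cc2)c1Br | intermediate
7 | 1-ethynyl-4-(methoxymethoxy)benzene | C#Cc1ccc(OCOC)cc1 | intermediate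
8 | {6-chloro-3-[(methoxymethoxy)methyl]-2-{[4-(methoxymethoxy)phenyl]ethynyl}phenyl}[4-(methoxymethoxy)phenyl]methanone | COCOCc1ccc(Cl)c(C(=O)c2ccc(OCOC)cc2)c1C#Cc1ccc(OCOC)cc1 | intermediate
9 | 4-bromobenzene-1,3-diol | Oc1ccc(Br)c(O)c1 | starting material
10 | 1-bromo-2,4-bis(methoxymethoxy)benzene | COCOc1ccc(Br)c(OCOC)c1 | intermediate
11 | [2,4-bis(methoxymethoxy)phenyl]lithium | [Li]c1ccc(OCOC)cc1OCOC | intermediate
12 | [2,4-bis(methoxymethoxy)phenyl]zinc chloride | Cl[Zn]c1ccc(OCOC)cc1OCOC | intermediate
13 | (BA)(Ar)methanone | COCOCc1ccc(-c2ccc(OCOC)cc2OCOC)c(C(=O)c2ccc(OCOC)cc2)c1C#Cc1ccc(OCOC)cc1 | intermediate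
14 | methyl (2E,4E)-hexa-2,4-dienoate | C/C=C/C=C/C(=O)OC | starting material
15 | methyl (2E,4E)-6-bromohexa-2,4-dienoate | BrC/C=C/C=C/C(=O)OC | intermediate
16 | [(2E,4E)-6-methoxy-6-oxohexa-2,4-dien-1-yl]indium dibromide (simplest form of the organoindium reagent) | COC(=O)/C=C/C=C/C[In](Br)Br | intermediate
17 | methyl (2E)-4-[(Ar)(BA)(hydroxy)methyl]hexa-2,5-dienoate (diastereomer mixture at C4 and C7) | COC(=O)/C=C/C(C=C)C(O)(c1ccc(OCOC)cc1)c1c(-c2ccc(OCOC)cc2OCOC)ccc(COCOC)c1C#Cc1ccc(OCOC)cc1 | intermediate
18 | (2E)-4-[(Ar)(BA)(hydroxy)methyl]hexa-2,5-dienoic acid (diastereomer mixture) | OC(=O)/C=C/C(C=C)C(O)(c1ccc(OCOC)cc1)c1c(-c2ccc(OCOC)cc2OCOC)ccc(COCOC)c1C#Cc1ccc(OCOC)cc1 | intermediate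
19 | (3E)-4-[(Ar)(BA)(hydroxy)methyl]hexa-1,3,5-trien-1-one | O=C=C/C=C(\C=C)C(O)(c1ccc(OCOC)cc1)c1c(-c2ccc(OCOC)cc2OCOC)ccc(COCOC)c1C#Cc1ccc(OCOC)cc1 | intermediate
20 | 4-[(Ar)(BA)(hydroxy)methyl]cyclohexa-2,4-dien-1-one | O=C1CC=C(C(O)(c2ccc(OCOC)cc2)c2c(-c3ccc(OCOC)cc3OCOC)ccc(COCOC)c2C#Cc2ccc(OCOC)cc2)C=C1 | intermediate
21 | 4-[(Ar)(BA)(hydroxy)methyl]phenol | Oc1ccc(cc1)C(O)(c1ccc(OCOC)cc1)c1c(-c2ccc(OCOC)cc2OCOC)ccc(COCOC)c1C#Cc1ccc(OCOC)cc1 | intermediate
22 | 4-[(Ar)(BA)methylidene]cyclohexa-2,5-dien-1-one (penta-O-MOM selaginellin F) | O=C1C=CC(=C(c2ccc(OCOC)cc2)c2c(-c3ccc(OCOC)cc3OCOC)ccc(COCOC)c2C#Cc2ccc(OCOC)cc2)C=C1 | intermediate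
23 | selaginellin F | O=C1C=CC(=C(c2ccc(O)cc2)c2c(-c3ccc(O)cc3O)ccc(CO)c2C#Cc2ccc(O)cc2)C=C1 | target

Total step count: 12. Longest linear sequence: 9 steps (1, 2, 3, 5, 7, 9, 10, 11, 12).

Steps most likely to fail

**Step 9.** Several things may go wrong here:
- The carbonyl group of 13 is flanked by two ortho substituents, so addition may be slow, and protonolysis or homocoupling of the organoindium reagent may win.
- The reagent may react through its ester-bearing or its metal-bearing terminus instead of C4.
- The indium alkoxide may add to the neighbouring alkyne.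

The fallback sets out from 13 and uses the more nucleophilic, ester-free reagent made from (2E)-5-bromopenta-1,3-diene and In, for which attack through the central carbon is the established outcome. It should give the bis-vinyl carbinol 1-(Ar)-1-(BA)-2-vinylbut-3-en-1-ol F1. Cross metathesis of one of its two vinyl groups with methyl acrylate (second-generation Hoveyda–Grubbs catalyst, CH2Cl2, 40 °C) then installs the E enoate. Either vinyl group leads to the same ring A. The fallback comes back to the route at 17.

**Step 11.** Deprotonation may deliver the ketene with the carbinol group cis to the ketene arm, which would then be captured by the C7 hydroxyl as a six-membered lactone. Ketene dimerisation or acylation of the freshly formed phenol may also compete.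

The fallback replaces the pericyclic closure by a cationic one and removes the C4=C5 geometry question:
1. Setting out from 17, mild acid (PPTS, toluene, 60 °C) should dehydrate the carbinol to the cross-conjugated trienoate methyl (2E)-4-[(Ar)(BA)methylidene]hexa-2,5-dienoate F2, which has no retro-addition pathway.
2. LiOH in aqueous THF then gives the acid (2E)-4-[(Ar)(BA)methylidene]hexa-2,5-dienoic acid F3.
3. 1-Chloro-N,N,2-trimethylprop-1-en-1-amine converts F3 into the acid chloride (2E)-4-[(Ar)(BA)methylidene]hexa-2,5-dienoyl chloride F4.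
4. Ionisation with AgOTf and 2,6-di-tert-butyl-4-methylpyridine (CH2Cl2, −78 to 0 °C) should start an intramolecular alkene acylation of the Darzens–Nenitzescu type.

In the acylium ion the charge is shared with C7 (ketene–diarylcarbenium form), which frees rotation about C5–C6. The terminus C2 of the 1,1-diarylbutadiene unit then attacks C1, and loss of a proton from C2 comes back to the route at 22.

**Step 12.** Three things may go wrong:
- In acid the quinone methide exists as its carbenium ion, which may be trapped irreversibly by the liberated 2'-phenol or by solvent.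
- The electron-rich alkyne may be protonated and take up water or the neighbouring hydroxymethyl oxygen.
- The benzylic MOM group may cleave incompletely.

The fallback is a redox detour that keeps C7 neutral during the acid step:
1. Setting out from 22, 1,6-reduction with NaBH4 (THF–MeOH, 0 °C) should give the leuco compound 4-[(Ar)(BA)methyl]phenol F5.
2. The same aqueous HCl treatment then removes the MOM groups to give the leuco form of the target, 4,4'-({2',4'-dihydroxy-4-(hydroxymethyl)-3-[(4-hydroxyphenyl)ethynyl]biphenyl-2-yl}methylene)diphenol F6.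
3. Dehydrogenation of the bis(4-hydroxyphenyl)methine C–H with one equivalent of DDQ (dioxane, rt), the standard oxidation of leuco triarylmethane dyes, comes back to the route at 23.

Further compounds
F1 | step 9 | 1-(Ar)-1-(BA)-2-vinylbut-3-en-1-ol | C=CC(C=C)C(O)(c1ccc(OCOC)cc1)c1c(-c2ccc(OCOC)cc2OCOC)ccc(COCOC)c1C#Cc1ccc(OCOC)cc1
F2 | step 11 | methyl (2E)-4-[(Ar)(BA)methylidene]hexa-2,5-dienoate | COC(=O)/C=C/C(C=C)=C(c1ccc(OCOC)cc1)c1c(-c2ccc(OCOC)cc2OCOC)ccc(COCOC)c1C#Cc1ccc(OCOC)cc1
F3 | step 11 | (2E)-4-[(Ar)(BA)methylidene]hexa-2,5-dienoic acid | OC(=O)/C=C/C(C=C)=C(c1ccc(OCOC)cc1)c1c(-c2ccc(OCOC)cc2OCOC)ccc(COCOC)c1C#Cc1ccc(OCOC)cc1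
F4 | step 11 | (2E)-4-[(Ar)(BA)methylidene]hexa-2,5-dienoyl chloride | ClC(=O)/C=C/C(C=C)=C(c1ccc(OCOC)cc1)c1c(-c2ccc(OCOC)cc2OCOC)ccc(COCOC)c1C#Cc1ccc(OCOC)cc1
F5 | step 12 | 4-[(Ar)(BA)methyl]phenol (racemic) | Oc1ccc(cc1)C(c1ccc(OCOC)cc1)c1c(-c2ccc(OCOC)cc2OCOC)ccc(COCOC)c1C#Cc1ccc(OCOC)cc1
F6 | step 12 | 4,4'-({2',4'-dihydroxy-4-(hydroxymethyl)-3-[(4-hydroxyphenyl)ethynyl]biphenyl-2-yl}methylene)diphenol | Oc1ccc(cc1)C(c1ccc(O)cc1)c1c(-c2ccc(O)cc2O)ccc(CO)c1C#Cc1ccc(O)cc1
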